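All constants belong to no real substance; the rest is arithmetic.

The constants to watch first are the two that compete for the partner: coupling with substrate against decay.

    partner + bis adduct → triple product + by-product (k1 = 0.86 L mol⁻¹ h⁻¹)
    single product → over-reaction product (k2 = 0.027 h⁻¹)
    single product ⇌ isomer of the product (K3 = 0.81, k3 = 0.025 h⁻¹)
    partner → decomposed reagent (k4 = 0.040 h⁻¹)
    partner + single product → bis adduct + by-product (k5 = 0.025 L mol⁻¹ h⁻¹)
    substrate + partner → single product + by-product (k6 = 0.22 L mol⁻¹ h⁻¹)

all flasks: time 3.0 d

| charge | substrate | partner | remark |
|---|---|---|---|
| red | 0.14 M | 0.252 M (fed, over 2.5 d) | all else is in the flask from the start; the feed brings no volume worth counting |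
| amber | 0.14 M (fed, over 2.5 d) | 0.252 M | all else is in the flask from the start; the feed brings no volume worth counting |
| blue | 0.14 M | 0.252 M | everything together at the start |

1. the flask with the highest amount of single product, in percent of the substrate charged ("all alike" if they lie within 1.5 percentage points) (red / amber / blue / all alike)
2. final single product, as a percentage of the substrate charged, in red
3. final single product, as a percentage of the substrate charged, in amber
4. final single product, as a percentage of the substrate charged, in blue

A partner molecule that is spent either couples or decays. I set the later couplings aside, since the one on single product has the constant 0.025 L mol⁻¹ h⁻¹, below that of the first coupling. So I folded the givens into one number, the coupling number φ = 0.770: the coupling rate constant times the charged substrate, over the decay constant of the partner. In words, these are the odds of a partner molecule at full substrate. Coupling runs slower than decay even there, and the odds fall as the substrate falls.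

At constant odds, 0.110 M of partner would couple. That overstates it, so I replaced the falling curve by the straight mean between charge and that end, 60.8 % of the charge. A second pass then gave 0.0804 M coupled, leaving 42.6 % of the substrate once the partner is spent.

The partner's feed time stands nowhere in this balance, so red and blue come out equal in it. Amber differs: its substrate arrives over 4.2 partner lifetimes, so its odds start low and I put it below them. One number was therefore not enough. Single product has a half-life of 1.1 d by the over-reaction step alone in blue, shorter than the run, so I chose red, whose product is made later. My reckoning gave no percentages.

The forecast also chose red, with 17 % in red, 7.3 % in amber and 9.5 % in blue, because feeding the partner “leaves the single product younger at the end”.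

Red came out highest at 17.3 %, against 10.5 % in blue and 6.96 % in amber. Over the first 2.5 d, mean substrate stood at 0.110 M in red and 0.0519 M in amber, so φ scales to odds of 0.606 and 0.285. In blue, with partner down to 1.63 %, substrate read 41 % against my 42.6 %, a gap of 1.3 percentage points that holds the error of the mean together with the later couplings I set aside.

Red read at 12 d is the same balance, and φ again gives 42.6 %. There the partner stands at 0 %, substrate at 40.3 % and single product at 1.10 %.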